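**Plan**
- Retrosynthesis: the 3-O- and 4'-O-benzyl groups and the 5-O-methyl group are put back. Ring C is then cut at C4–C4a (to an acrylic acid), at O1–C2 (to a phenol and an enol triflate), and last at C2–C3 (to an ester enolate and an aroyl chloride).
- Forward: rings A and B are bought. The C2–C3–C4 chain is built on ring B by a crossed Claisen acylation and joined to ring A through O1 by vinylic substitution. Ring C closes last.
- The C8 oxygen enters masked as the formyl group of the salicylaldehyde. A Baeyer–Villiger oxidation reveals it, so O8 alone is acetylated while every other phenol is still capped.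
- Enabling feature: a chain tethered at O1 can reach only C8 and C4a of ring A. C8 carries the acetoxy group. C4a is a free CH lying ortho to O1, ortho to the C5 oxygen and para to the C7 methoxy group.
- Stereochemistry: the target has no stereocentre. Only the C2=C3 geometry of the open-chain compounds matters; it is set by triflation of a chelated enolate and can correct itself under acid.

Key step: step 8

Remark: flavone numbering (O1, C2, C3, C4, C4a, C5–C8, C8a, ring B primed) is also used for the open-chain intermediates. The β-keto ester is racemic at C3, and that centre disappears on enolisation.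

**Step 1**
Reactants: 1 benzyl alcohol; 2 tert-butyl bromoacetate
Product: 3 tert-butyl 2-(benzyloxy)acetate
Conditions: NaH, THF, 0 °C; then 2, cat. Bu4NI, 0 °C → rt
Reagents that add atoms: none
Why: Williamson ether synthesis, in which the sodium alkoxide of 1 displaces the primary, carbonyl-activated bromide by SN2 while the bulky tert-butyl ester resists transesterification.

**Step 2**
Reactants: 3 tert-butyl 2-(benzyloxy)acetate; 4 4-(benzyloxy)benzoyl chloride
Product: 5 tert-butyl 2-(benzyloxy)-3-[4-(benzyloxy)phenyl]-3-oxopropanoate (racemic)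
Conditions: 3 (2 equiv), LiN(iPr)2 (2 equiv), THF, –78 °C; then 4 (1 equiv), –78 → –30 °C; aq. NH4Cl
Reagents that add atoms: none
Why: Crossed Claisen C-acylation, in which the lithium enolate of a tert-butyl ester that is slow to self-condense attacks an aroyl chloride that cannot enolise, and the second equivalent of enolate takes up the acidic C3–H of the product so that it is not acylated twice.

**Step 3**
Reactants: 5 tert-butyl 2-(benzyloxy)-3-[4-(benzyloxy)phenyl]-3-oxopropanoate
Product: 6 tert-butyl (E)-2-(benzyloxy)-3-[4-(benzyloxy)phenyl]-3-(trifluoromethylsulfonyloxy)prop-2-enoate (triflate and ester cis)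
Conditions: LiOSO2CF3, Et3N, CH2Cl2, 0 °C; then (CF3SO2)2O, 0 °C
Reagents that add atoms: trifluoromethanesulfonic anhydride, O=S(=O)(OS(=O)(=O)C(F)(F)F)C(F)(F)F
Why: O-sulfonylation of a β-keto ester enolate, in which lithium chelates the ketone and ester oxygens during soft enolisation so that the isomer with triflate and ester cis (E by the priority rules) should prevail, and the product has no hydrogen through which the triflate could eliminate.

**Step 4**
Reactants: 6 the (E)-enol triflate; 7 2-hydroxy-4,6-dimethoxybenzaldehyde
Product: 8 tert-butyl (E)-2-(benzyloxy)-3-[4-(benzyloxy)phenyl]-3-(2-formyl-3,5-dimethoxyphenoxy)prop-2-enoate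
Conditions: Cs2CO3, MeCN, rt → 50 °C
Reagents that add atoms: none
Why: Vinylic nucleophilic substitution by addition–elimination, in which the caesium phenoxide of 7 adds to the ester-conjugated carbon bearing the triflate and triflate leaves from the short-lived ester enolate, normally with retention of geometry, to form the O1–C2 bond.

**Step 5**
Reactants: 8 the formyl aryl vinyl ether
Product: 9 tert-butyl (E)-2-(benzyloxy)-3-[4-(benzyloxy)phenyl]-3-[2-(formyloxy)-3,5-dimethoxyphenoxy]prop-2-enoate
Conditions: mCPBA, CH2Cl2, 0 °C → rt; cold aq. Na2S2O3/NaHCO3 wash, used crude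
Reagents that add atoms: 3-chloroperoxybenzoic acid, O=C(OO)c1cccc(Cl)c1
Why: Baeyer–Villiger (Dakin-type) oxidation, in which the peracid adds to the formyl group and the 2,4,6-trioxygenated aryl group migrates far better than hydrogen, while the tetrasubstituted, ester-conjugated C2=C3 bond is too hindered and too electron-poor to be epoxidised at this temperature.

**Step 6**
Reactants: 9 the aryl formate
Product: 11 tert-butyl (E)-3-(2-acetoxy-3,5-dimethoxyphenoxy)-2-(benzyloxy)-3-[4-(benzyloxy)phenyl]prop-2-enoate, via free phenol 10 (not isolated)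
Conditions: morpholine (1 equiv), CH2Cl2, 0 °C; then Ac2O, pyridine, cat. DMAP, 0 °C → rt
Reagents that add atoms: acetic anhydride, CC(=O)OC(C)=O
Why: Aminolysis of the very reactive aryl formate frees the C8 hydroxyl without building up its phenoxide, which could add in conjugate fashion to C2, and DMAP-catalysed acetylation caps it at once.

**Step 7**
Reactants: 11 the acetoxy tert-butyl ester
Product: 12 (E)-3-(2-acetoxy-3,5-dimethoxyphenoxy)-2-(benzyloxy)-3-[4-(benzyloxy)phenyl]prop-2-enoic acid
Conditions: CF3CO2H–CH2Cl2 (1:4), dry, 0 °C → rt; co-evaporation with toluene, used directly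
Reagents that add atoms: none
Why: Acidolysis of a tert-butyl ester by loss of isobutene, which the aryl acetate, the benzyl ethers and (without water) the enol ethers tolerate, and tert-butylation of ring A is disfavoured because both of its free carbons are flanked by two oxygen substituents.

**Step 8**
Reactants: 12 the (E)-3-aryloxyacrylic acid
Product: 14 8-acetoxy-3-(benzyloxy)-2-[4-(benzyloxy)phenyl]-5,7-dimethoxy-4H-chromen-4-one, via mixed trifluoroacetic anhydride 13 (not isolated)
Conditions: (CF3CO)2O (2 equiv), CH2Cl2, 0 °C → rt; cold aq. NaHCO3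
Reagents that add atoms: none
Why: The anhydride converts the carboxyl group of 12 into mixed anhydride 13, whose acyl carbon (as such, or after ionisation to the acylium ion under the CF3CO2H released) is attacked by C4a of ring A, and loss of the C4a proton from the arenium ion restores aromaticity and leaves the C4 ketone. The closest known reaction type is the intramolecular Friedel–Crafts acylation of 3-aryloxyacrylic and 2-aryloxybenzoic acids to chromones and xanthones with (CF3CO)2O or P2O5 in MeSO3H. Ring C closes as a six-membered ring (O1, C2, C3, C4, C4a, C8a) by 6-exo-trig attack of the arene on the anhydride carbonyl, which the E geometry allows because carboxyl and aryloxy groups sit cis on C2=C3. No stereocentre is formed, and any Z isomer can reach the reactive form because reversible protonation at C3 gives a C2 cation stabilised by O1 and ring B, around whose C2–C3 bond rotation is free. Site selectivity is needed between C4a, C6 and ring B: the O1 tether reaches only the two ortho carbons, C8 is blocked by the acetoxy group, C6 is out of reach, and closure onto ring B would need the Z isomer, a five-membered ring and a carbon meta to the 4'-benzyloxy donor. Because three oxygens push electron density onto C4a (O1 and the C5 methoxy ortho, the C7 methoxy para), neither a Lewis acid nor heat is required, so the acetate and both benzyl ethers should persist, and the new C4 carbonyl deactivates ring A against trifluoroacetylation at C6.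

**Step 9**
Reactants: 14 the protected flavonol
Product: 15 pollenitin 8-acetate, 8-acetoxy-3,5-dihydroxy-2-(4-hydroxyphenyl)-7-methoxy-4H-chromen-4-one
Conditions: BCl3 (6 equiv, 1 M in CH2Cl2), C6HMe5 (6 equiv), CH2Cl2, –78 → 0 °C; ice-water quench
Reagents that add atoms: none
Why: BCl3 with pentamethylbenzene as cation trap is an established Lewis acid debenzylation that does not spare benzyl ethers in favour of methyl ethers, so it is used for all three cleavages at once: both benzyl groups go at low temperature and the C5 methyl group, held in a chelate with the C4 carbonyl, is removed by chloride on warming, whereas the unchelated C7 methyl ether and the C8 acetate should stay intact at or below 0 °C.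

**Compound list**
1 | benzyl alcohol | OCc1ccccc1 | starting material
2 | tert-butyl bromoacetate | BrCC(=O)OC(C)(C)C | starting material
3 | tert-butyl 2-(benzyloxy)acetate | O=C(COCc1ccccc1)OC(C)(C)C | intermediate
4 | 4-(benzyloxy)benzoyl chloride | O=C(Cl)c1ccc(OCc2ccccc2)cc1 | starting material
5 | tert-butyl 2-(benzyloxy)-3-[4-(benzyloxy)phenyl]-3-oxopropanoate (racemic) | O=C(c1ccc(OCc2ccccc2)cc1)C(OCc1ccccc1)C(=O)OC(C)(C)C | intermediate
6 | tert-butyl (E)-2-(benzyloxy)-3-[4-(benzyloxy)phenyl]-3-(trifluoromethylsulfonyloxy)prop-2-enoate | CC(C)(C)OC(=O)/C(OCc1ccccc1)=C(/c1ccc(OCc2ccccc2)cc1)OS(=O)(=O)C(F)(F)F | intermediate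
7 | 2-hydroxy-4,6-dimethoxybenzaldehyde | COc1cc(O)c(C=O)c(OC)c1 | starting material
8 | tert-butyl (E)-2-(benzyloxy)-3-[4-(benzyloxy)phenyl]-3-(2-formyl-3,5-dimethoxyphenoxy)prop-2-enoate | CC(C)(C)OC(=O)/C(OCc1ccccc1)=C(/c1ccc(OCc2ccccc2)cc1)Oc1cc(OC)cc(OC)c1C=O | intermediate
9 | tert-butyl (E)-2-(benzyloxy)-3-[4-(benzyloxy)phenyl]-3-[2-(formyloxy)-3,5-dimethoxyphenoxy]prop-2-enoate | CC(C)(C)OC(=O)/C(OCc1ccccc1)=C(/c1ccc(OCc2ccccc2)cc1)Oc1cc(OC)cc(OC)c1OC=O | intermediate
10 | tert-butyl (E)-2-(benzyloxy)-3-[4-(benzyloxy)phenyl]-3-(2-hydroxy-3,5-dimethoxyphenoxy)prop-2-enoate | CC(C)(C)OC(=O)/C(OCc1ccccc1)=C(/c1ccc(OCc2ccccc2)cc1)Oc1cc(OC)cc(OC)c1O | intermediate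
11 | tert-butyl (E)-3-(2-acetoxy-3,5-dimethoxyphenoxy)-2-(benzyloxy)-3-[4-(benzyloxy)phenyl]prop-2-enoate | CC(C)(C)OC(=O)/C(OCc1ccccc1)=C(/c1ccc(OCc2ccccc2)cc1)Oc1cc(OC)cc(OC)c1OC(C)=O | intermediate
12 | (E)-3-(2-acetoxy-3,5-dimethoxyphenoxy)-2-(benzyloxy)-3-[4-(benzyloxy)phenyl]prop-2-enoic acid | OC(=O)/C(OCc1ccccc1)=C(/c1ccc(OCc2ccccc2)cc1)Oc1cc(OC)cc(OC)c1OC(C)=O | intermediate
13 | mixed anhydride of 12 and trifluoroacetic acid | O=C(OC(=O)C(F)(F)F)/C(OCc1ccccc1)=C(/c1ccc(OCc2ccccc2)cc1)Oc1cc(OC)cc(OC)c1OC(C)=O | intermediate
14 | 8-acetoxy-3-(benzyloxy)-2-[4-(benzyloxy)phenyl]-5,7-dimethoxy-4H-chromen-4-one | COc1cc(OC)c2c(=O)c(OCc3ccccc3)c(-c3ccc(OCc4ccccc4)cc3)oc2c1OC(C)=O | intermediate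
15 | pollenitin 8-acetate | COc1cc(O)c2c(=O)c(O)c(-c3ccc(O)cc3)oc2c1OC(C)=O | target

Total step count: 9. Longest linear sequence: 9 (steps 1–9).

**Steps most likely to fail**

Step 4.
- What may go wrong: the hindered, weakly nucleophilic salicylaldehyde phenoxide may add only slowly to C2. That carbon is deactivated by the C3 benzyloxy group and by the p-benzyloxyphenyl ring. Attack at sulfur (triflyl transfer) could then win and return the keto ester.
- Fallback: the polar addition–elimination is replaced by a C–O cross-coupling catalysed by zerovalent palladium. It sets out from 6 (with 7) and comes back at 8.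
- Conditions: Pd2(dba)3, 2-di-tert-butylphosphino-2',4',6'-triisopropylbiphenyl, K3PO4, toluene, 90 °C.
- Oxidative addition into the C–OTf bond and reductive elimination of the aryl vinyl ether do not depend on the electrophilicity of C2. The sparingly soluble base keeps the free phenoxide concentration low. This fallback makes no new compound (F0).

Step 5.
- What may go wrong: peracid oxidation of the doubly oxygenated C2=C3 bond may compete with aryl migration. The C8 oxygen, once freed next to the aryl vinyl ether, may add to C2.
- Fallback: the order of oxidation and ring closure is reversed. It sets out from 8 and comes back at 14.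
- CF3CO2H cleaves the ester to (E)-2-(benzyloxy)-3-[4-(benzyloxy)phenyl]-3-(2-formyl-3,5-dimethoxyphenoxy)prop-2-enoic acid F1.
- (CF3CO)2O with catalytic CF3SO3H takes F1 through its mixed trifluoroacetic anhydride F2 to 3-(benzyloxy)-2-[4-(benzyloxy)phenyl]-5,7-dimethoxy-4-oxo-4H-chromene-8-carbaldehyde F3. C4a is meta to the formyl group and still has three oxygen donors.
- With C2=C3 now inside the pyranone and O1 locked in ring C, mCPBA gives 3-(benzyloxy)-2-[4-(benzyloxy)phenyl]-5,7-dimethoxy-4-oxo-4H-chromen-8-yl formate F4.
- Morpholine then gives 3-(benzyloxy)-2-[4-(benzyloxy)phenyl]-8-hydroxy-5,7-dimethoxy-4H-chromen-4-one F5, and Ac2O/pyridine gives 14.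

Step 9.
- What may go wrong: the C8 acetyl group may be lost to the Lewis acid or during hydrolysis of the boron chelates. The C5 methyl ether may cleave incompletely once boron is bound at O3 and the C4 carbonyl. Benzyl cations may alkylate ring A.
- Fallback: the two kinds of cleavage are separated and no benzyl cation is generated. It sets out from 14 and comes back at 15.
- Neutral hydrogenolysis (H2, Pd/C, EtOAc–THF) gives 8-acetoxy-3-hydroxy-2-(4-hydroxyphenyl)-5,7-dimethoxy-4H-chromen-4-one F6.
- The mild chelating reagent MgI2·OEt2 in THF then removes only the methyl group peri to the C4 carbonyl.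

**Further compounds**
F0 | step 4 | none | none
F1 | step 5 | (E)-2-(benzyloxy)-3-[4-(benzyloxy)phenyl]-3-(2-formyl-3,5-dimethoxyphenoxy)prop-2-enoic acid | OC(=O)/C(OCc1ccccc1)=C(/c1ccc(OCc2ccccc2)cc1)Oc1cc(OC)cc(OC)c1C=O
F2 | step 5 | mixed anhydride of F1 and trifluoroacetic acid | O=C(OC(=O)C(F)(F)F)/C(OCc1ccccc1)=C(/c1ccc(OCc2ccccc2)cc1)Oc1cc(OC)cc(OC)c1C=O
F3 | step 5 | 3-(benzyloxy)-2-[4-(benzyloxy)phenyl]-5,7-dimethoxy-4-oxo-4H-chromene-8-carbaldehyde | COc1cc(OC)c2c(=O)c(OCc3ccccc3)c(-c3ccc(OCc4ccccc4)cc3)oc2c1C=O
F4 | step 5 | 3-(benzyloxy)-2-[4-(benzyloxy)phenyl]-5,7-dimethoxy-4-oxo-4H-chromen-8-yl formate | COc1cc(OC)c2c(=O)c(OCc3ccccc3)c(-c3ccc(OCc4ccccc4)cc3)oc2c1OC=O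
F5 | step 5 | 3-(benzyloxy)-2-[4-(benzyloxy)phenyl]-8-hydroxy-5,7-dimethoxy-4H-chromen-4-one | COc1cc(OC)c2c(=O)c(OCc3ccccc3)c(-c3ccc(OCc4ccccc4)cc3)oc2c1O
F6 | step 9 | 8-acetoxy-3-hydroxy-2-(4-hydroxyphenyl)-5,7-dimethoxy-4H-chromen-4-one | COc1cc(OC)c2c(=O)c(O)c(-c3ccc(O)cc3)oc2c1OC(C)=O
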